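**Retrosynthetic overview**

1. Target ⇐ desilylation ⇐ Mitsunobu esterification with 3-methylbut-2-enoic acid (inverts C1, installs the ester) ⇐ matched Sharpless epoxidation of a (1R)-dienol ⇐ CBS reduction of a macrocyclic cross-conjugated dienone.
2. Key step: the eleven-membered ring is closed by a carbonylative Stille macrocyclisation. C1 is carbon monoxide, inserted between a C2 (E)-vinylstannane and a C11 (E)-vinyl iodide of an open chain.
3. Open chain ⇐ E-selective Horner–Wadsworth–Emmons olefination at C6=C7 (ester later reduced to the CH2OH) between a C6 aldehyde and a phosphonate carrying C7–C11.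
4. Quaternary C4 ⇐ Johnson–Claisen rearrangement with 1,3-chirality transfer from a lipase-resolved (S)-allylic alcohol; the propenyl group then becomes aldehyde, alkyne and stannane; the side chain comes from HWE olefination and MeMgBr addition.
5. Ring order: carbocycle first (step 18), oxirane second (step 20).

Assumption: ring atoms are numbered C1 (ester-bearing CH), C2=C3, C4 (quaternary), C5, C6=C7, C8, C9, C10, C11 (methyl-bearing oxirane carbon), which makes the target (1S,2E,4R,6E,10R,11S) with a threo C1–O/oxirane relationship; common reagents, catalysts and solvents are bought.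

**Route**

Step 1
Reactants: 1 tert-butyl(but-3-yn-1-yloxy)dimethylsilane; 2 acetaldehyde
Product: 4 rac-(E)-6-(tert-butyldimethylsilyloxy)-4-methylhex-3-en-2-ol, via alkenylalane 3 (not isolated)
Conditions: Me3Al (2 equiv), Cp2ZrCl2 (0.2 equiv), CH2Cl2, 0 °C → rt; n-BuLi, −78 °C; 2, THF, −78 → 0 °C; aq. potassium sodium tartrate
Reagents that add atoms: trimethylaluminium, C[Al](C)C
Why: Negishi zirconium-catalysed carboalumination adds methyl and aluminium syn across the terminal alkyne (methyl to the internal carbon), and the resulting (E)-alkenylalane, activated with n-BuLi, adds to acetaldehyde with retention of olefin geometry, the carbinol centre being formed racemic at this point.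

Step 2
Reactants: 4 rac-(E)-6-(tert-butyldimethylsilyloxy)-4-methylhex-3-en-2-ol
Product: 5 (2S,3E)-6-(tert-butyldimethylsilyloxy)-4-methylhex-3-en-2-ol
Conditions: immobilised Candida antarctica lipase B, vinyl acetate, hexane, 25 °C, stopped at about 52% conversion
Reagents that add atoms: none
Why: Lipase-catalysed kinetic resolution by transesterification, in which (Kazlauskas' rule) the enzyme acetylates the (R)-enantiomer of this methyl carbinol and leaves the (S)-alcohol in high ee.

Step 3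
Reactants: 5 (2S,3E)-6-(tert-butyldimethylsilyloxy)-4-methylhex-3-en-2-ol
Product: 7 methyl (3S,4E)-3-[2-(tert-butyldimethylsilyloxy)ethyl]-3-methylhex-4-enoate, via ketene acetal 6 (not isolated)
Conditions: MeC(OMe)3 (6 equiv), EtCO2H (0.1 equiv), xylene, 135 °C, MeOH distilled off
Reagents that add atoms: trimethyl orthoacetate, COC(C)(OC)OC
Why: Johnson–Claisen [3,3]-sigmatropic rearrangement through a chair transition state with the carbinol methyl equatorial (the axial alternative suffers A(1,3) strain with the Z-methyl of the trisubstituted alkene), so the C–O chirality is transferred suprafacially to the new quaternary carbon (future C4) and the new alkene is E.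

Step 4
Reactants: 7 methyl (3S,4E)-3-[2-(tert-butyldimethylsilyloxy)ethyl]-3-methylhex-4-enoate
Product: 9 methyl (3S)-5-(tert-butyldimethylsilyloxy)-3-formyl-3-methylpentanoate, via ozonide 8 (not isolated)
Conditions: O3, CH2Cl2, −78 °C; PPh3, −78 °C → rt
Reagents that add atoms: ozone, [O-][O+]=O
Why: Ozonolysis with reductive work-up cleaves the only C=C bond and unmasks the future C3 aldehyde on the quaternary carbon, which has no α-hydrogen and cannot epimerise.

Step 5
Reactants: 9 methyl (3S)-5-(tert-butyldimethylsilyloxy)-3-formyl-3-methylpentanoate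
Product: 10 methyl (3S)-3-[2-(tert-butyldimethylsilyloxy)ethyl]-3-methylpent-4-ynoate
Conditions: dimethyl (1-diazo-2-oxopropyl)phosphonate, K2CO3, MeOH, 0 °C → rt
Reagents that add atoms: dimethyl (1-diazo-2-oxopropyl)phosphonate, COP(=O)(OC)C(=[N+]=[N-])C(C)=O
Why: Seyferth–Gilbert homologation in the Ohira–Bestmann variant converts the non-enolisable aldehyde into the terminal alkyne (C2≡C3) under mild conditions in which the methyl ester stays a methyl ester.

Step 6
Reactants: 10 methyl (3S)-3-[2-(tert-butyldimethylsilyloxy)ethyl]-3-methylpent-4-ynoate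
Product: 11 methyl (3S,4E)-3-[2-(tert-butyldimethylsilyloxy)ethyl]-3-methyl-5-(tributylstannyl)pent-4-enoate
Conditions: Bu3SnH (1.2 equiv), PdCl2(PPh3)2 (2 mol%), THF, 0 °C → rt
Reagents that add atoms: tributyltin hydride, CCCC[SnH](CCCC)CCCC
Why: Palladium-catalysed syn-hydrostannation of a terminal alkyne on a fully substituted carbon puts tin on the unhindered terminus and gives the (E)-vinylstannane at C2.

Step 7
Reactants: 11 methyl (3S,4E)-3-[2-(tert-butyldimethylsilyloxy)ethyl]-3-methyl-5-(tributylstannyl)pent-4-enoate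
Product: 12 (3S,4E)-3-[2-(tert-butyldimethylsilyloxy)ethyl]-3-methyl-5-(tributylstannyl)pent-4-enal
Conditions: iBu2AlH (1.1 equiv), CH2Cl2, −78 °C; MeOH; aq. potassium sodium tartrate
Reagents that add atoms: none
Why: Partial ester-to-aldehyde reduction with one equivalent of iBu2AlH at −78 °C is a standard transformation that the vinylstannane and the silyl ether survive.

Step 8
Reactants: 12 (3S,4E)-3-[2-(tert-butyldimethylsilyloxy)ethyl]-3-methyl-5-(tributylstannyl)pent-4-enal; 13 dimethyl (2-oxopropyl)phosphonate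
Product: 14 (3E,6R,7E)-6-[2-(tert-butyldimethylsilyloxy)ethyl]-6-methyl-8-(tributylstannyl)octa-3,7-dien-2-one
Conditions: NaH, 13, THF, 0 °C; then 12, 0 °C → rt
Reagents that add atoms: none
Why: Horner–Wadsworth–Emmons olefination with a stabilised β-ketophosphonate anion gives the (E)-enone of the side chain.

Step 9
Reactants: 14 (3E,6R,7E)-6-[2-(tert-butyldimethylsilyloxy)ethyl]-6-methyl-8-(tributylstannyl)octa-3,7-dien-2-one
Product: 15 (3E,6R,7E)-6-[2-(tert-butyldimethylsilyloxy)ethyl]-2,6-dimethyl-8-(tributylstannyl)octa-3,7-dien-2-ol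
Conditions: CeCl3 (anhydrous, 1.5 equiv), MeMgBr (1.5 equiv), THF, −78 °C; aq. NH4Cl
Reagents that add atoms: methylmagnesium bromide, C[Mg]Br
Why: Cerium-mediated 1,2-addition of the methyl Grignard reagent to the enone (CeCl3 suppresses enolisation and conjugate addition) gives the tertiary allylic alcohol, and a Grignard reagent does not transmetalate the vinylstannane.

Step 10
Reactants: 15 (3E,6R,7E)-6-[2-(tert-butyldimethylsilyloxy)ethyl]-2,6-dimethyl-8-(tributylstannyl)octa-3,7-dien-2-ol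
Product: 16 (3R,5E)-3,7-dimethyl-3-[(E)-2-(tributylstannyl)ethenyl]oct-5-ene-1,7-diol
Conditions: TBAF, THF, 0 °C → rt
Reagents that add atoms: none
Why: Fluoride-mediated desilylation removes the primary silyl ether and leaves the vinylstannane and tertiary alcohol untouched.

Step 11
Reactants: 16 (3R,5E)-3,7-dimethyl-3-[(E)-2-(tributylstannyl)ethenyl]oct-5-ene-1,7-diol
Product: 17 (3R,5E)-7-hydroxy-3,7-dimethyl-3-[(E)-2-(tributylstannyl)ethenyl]oct-5-enal
Conditions: Dess–Martin periodinane, pyridine, CH2Cl2, 0 °C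
Reagents that add atoms: none
Why: Dess–Martin oxidation converts the primary alcohol into the C6 aldehyde, the tertiary alcohol cannot be oxidised and the pyridine buffer protects the acid-sensitive vinylstannane.

Step 12
Reactants: 18 pent-3-yn-1-ol
Product: 20 (E)-4-iodopent-3-en-1-ol, via alkenylzirconocene 19 (not isolated)
Conditions: Cp2Zr(H)Cl (2.5 equiv), THF, 40 °C; then iodine, 0 °C
Reagents that add atoms: iodine, [I][I]
Why: Hydrozirconation–iodination, in which Zr–H adds syn to the internal alkyne, excess Cp2Zr(H)Cl equilibrates zirconium to the carbon next to the small methyl group, and iodinolysis with retention gives the (E)-2-iodoalkene.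

Step 13
Reactants: 20 (E)-4-iodopent-3-en-1-ol
Product: 21 (E)-2,5-diiodopent-2-ene
Conditions: iodine, PPh3, imidazole, CH2Cl2, 0 °C → rt, dark
Reagents that add atoms: iodine, [I][I]
Why: Appel-type iodination converts the primary alcohol into the iodide by SN2 displacement of an alkoxyphosphonium ion without touching the vinyl iodide.

Step 14
Reactants: 21 (E)-2,5-diiodopent-2-ene; 22 triethyl phosphonoacetate
Product: 23 ethyl (5E)-2-(diethoxyphosphoryl)-6-iodohept-5-enoate (racemic at C2)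
Conditions: NaH, 22 (2 equiv), DMF, 0 °C → rt; then 21, 50 °C
Reagents that add atoms: none
Why: SN2 C-alkylation of the sodium salt of the phosphonoacetate with the primary iodide, in which the soft stabilised carbanion favours substitution over elimination and the vinyl iodide is inert.

Step 15
Reactants: 17 (3R,5E)-7-hydroxy-3,7-dimethyl-3-[(E)-2-(tributylstannyl)ethenyl]oct-5-enal; 23 ethyl (5E)-2-(diethoxyphosphoryl)-6-iodohept-5-enoate
Product: 24 ethyl (2E,5R,7E)-9-hydroxy-2-[(E)-4-iodopent-3-en-1-yl]-5,9-dimethyl-5-[(E)-2-(tributylstannyl)ethenyl]deca-2,7-dienoate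
Conditions: NaH, 23, THF, 0 °C; then 17, 0 °C → rt
Reagents that add atoms: none
Why: Horner–Wadsworth–Emmons olefination of an α-alkyl phosphonoacetate with an unbranched aldehyde gives the trisubstituted (E)-enoate (C5 trans to the ester and cis to C8), which is the C6=C7 geometry of the target.

Step 16
Reactants: 24 ethyl (2E,5R,7E)-9-hydroxy-2-[(E)-4-iodopent-3-en-1-yl]-5,9-dimethyl-5-[(E)-2-(tributylstannyl)ethenyl]deca-2,7-dienoate
Product: 25 (2E,5R,7E)-2-[(E)-4-iodopent-3-en-1-yl]-5,9-dimethyl-5-[(E)-2-(tributylstannyl)ethenyl]deca-2,7-diene-1,9-diol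
Conditions: iBu2AlH (3.5 equiv), CH2Cl2, −78 °C; aq. potassium sodium tartrate
Reagents that add atoms: none
Why: 1,2-Reduction of the conjugated ester to the allylic alcohol with iBu2AlH at −78 °C leaves the vinyl iodide, vinylstannane and alkenes intact.

Step 17
Reactants: 25 (2E,5R,7E)-2-[(E)-4-iodopent-3-en-1-yl]-5,9-dimethyl-5-[(E)-2-(tributylstannyl)ethenyl]deca-2,7-diene-1,9-diol
Product: 26 (3E,6R,8E)-10-(tert-butyldimethylsilyloxy)-9-[(E)-4-iodopent-3-en-1-yl]-2,6-dimethyl-6-[(E)-2-(tributylstannyl)ethenyl]deca-3,8-dien-2-ol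
Conditions: TBSCl, imidazole, CH2Cl2, 0 °C
Reagents that add atoms: tert-butyldimethylsilyl chloride, C[Si](C)(Cl)C(C)(C)C
Why: Silylation is selective for the primary allylic alcohol over the hindered tertiary one and masks the C7 hydroxymethyl group for the carbonylation and the later esterification.

Step 18
Reactants: 26 (3E,6R,8E)-10-(tert-butyldimethylsilyloxy)-9-[(E)-4-iodopent-3-en-1-yl]-2,6-dimethyl-6-[(E)-2-(tributylstannyl)ethenyl]deca-3,8-dien-2-ol
Product: 27 (2E,4R,6E,10E)-7-[(tert-butyldimethylsilyloxy)methyl]-4-[(E)-4-hydroxy-4-methylpent-2-en-1-yl]-4,11-dimethylcycloundeca-2,6,10-trien-1-one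
Conditions: Pd2(dba)3 (5 mol%), AsPh3 (20 mol%), LiCl, CO (3 atm), DMF, 50 °C, syringe-pump addition of 26 over 24 h (final 1 mM)
Reagents that add atoms: carbon monoxide, [C-]#[O+]
Why: Carbonylative Stille coupling run as a macrocyclisation, in which oxidative addition of zerovalent palladium into the C11–iodine bond, CO insertion under pressure, intramolecular transmetalation with the (E)-vinylstannane and reductive elimination close the eleven-membered cross-conjugated dienone with both olefin geometries retained, high dilution suppressing oligomers and the CO pressure suppressing direct coupling.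

Step 19
Reactants: 27 (2E,4R,6E,10E)-7-[(tert-butyldimethylsilyloxy)methyl]-4-[(E)-4-hydroxy-4-methylpent-2-en-1-yl]-4,11-dimethylcycloundeca-2,6,10-trien-1-one
Product: 28 (1R,2E,4R,6E,10E)-7-[(tert-butyldimethylsilyloxy)methyl]-4-[(E)-4-hydroxy-4-methylpent-2-en-1-yl]-4,11-dimethylcycloundeca-2,6,10-trien-1-ol
Conditions: (S)-2-methyl-CBS-oxazaborolidine (0.5 equiv), catecholborane (2 equiv), toluene, −78 °C; MeOH; aq. NaOH
Reagents that add atoms: none
Why: Corey–Bakshi–Shibata reduction, in which the (S)-oxazaborolidine is expected to treat the α-methyl-substituted alkenyl arm (C11 side) as the large group and deliver hydride 1,2 to give the (1R)-alcohol, any 1S epimer being left unreacted by the matched epoxidation that follows.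

Step 20
Reactants: 28 (1R,2E,4R,6E,10E)-7-[(tert-butyldimethylsilyloxy)methyl]-4-[(E)-4-hydroxy-4-methylpent-2-en-1-yl]-4,11-dimethylcycloundeca-2,6,10-trien-1-ol
Product: 29 (1R,2E,4R,6E,10R,11R)-10,11-epoxy-7-[(tert-butyldimethylsilyloxy)methyl]-4-[(E)-4-hydroxy-4-methylpent-2-en-1-yl]-4,11-dimethylcycloundeca-2,6-dien-1-ol
Conditions: Ti(OiPr)4 (1.2 equiv), D-(−)-diisopropyl tartrate (1.5 equiv), t-BuOOH (2 equiv, in decane), 4 Å molecular sieves, CH2Cl2, −20 °C
Reagents that add atoms: tert-butyl hydroperoxide, CC(C)(C)OO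
Why: Sharpless asymmetric epoxidation in its matched kinetic-resolution mode, in which the (1R)-carbinol is the fast-reacting configuration with the D-(−)-tartrate for the electron-rich trisubstituted C10=C11 alkene (the hindered C2=C3 alkene is the mismatched one) and oxygen is delivered to give the erythro (1R,10R,11R)-epoxy alcohol, setting C10 and C11.

Step 21
Reactants: 29 (1R,2E,4R,6E,10R,11R)-10,11-epoxy-7-[(tert-butyldimethylsilyloxy)methyl]-4-[(E)-4-hydroxy-4-methylpent-2-en-1-yl]-4,11-dimethylcycloundeca-2,6-dien-1-ol; 30 3-methylbut-2-enoic acid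
Product: 31 (1S,2E,4R,6E,10R,11S)-10,11-epoxy-7-[(tert-butyldimethylsilyloxy)methyl]-4-[(E)-4-hydroxy-4-methylpent-2-en-1-yl]-4,11-dimethylcycloundeca-2,6-dien-1-yl 3-methylbut-2-enoate
Conditions: 30, PPh3, DIAD, toluene, 0 °C → rt
Reagents that add atoms: none
Why: Mitsunobu esterification, in which the allylic C1 oxyphosphonium ion (no β-hydrogen to eliminate, SN2′ blocked by the quaternary C4) is displaced by the carboxylate in an SN2 reaction with inversion, turning the erythro 1R alcohol into the threo 1S ester of the target while the tertiary alcohol does not react.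

Step 22
Reactants: 31 (1S,2E,4R,6E,10R,11S)-10,11-epoxy-7-[(tert-butyldimethylsilyloxy)methyl]-4-[(E)-4-hydroxy-4-methylpent-2-en-1-yl]-4,11-dimethylcycloundeca-2,6-dien-1-yl 3-methylbut-2-enoate
Product: 32 CNP0248133.1, (1S,2E,4R,6E,10R,11S)-10,11-epoxy-7-(hydroxymethyl)-4-[(E)-4-hydroxy-4-methylpent-2-en-1-yl]-4,11-dimethylcycloundeca-2,6-dien-1-yl 3-methylbut-2-enoate
Conditions: TBAF, AcOH (1:1), THF, 0 °C → rt
Reagents that add atoms: none
Why: Buffered fluoride desilylation cleaves the primary silyl ether while the hindered unsaturated ester, the epoxide and the tertiary alcohol are stable.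

**Compound list**

1 | tert-butyl(but-3-yn-1-yloxy)dimethylsilane | C#CCCO[Si](C)(C)C(C)(C)C | starting material
2 | acetaldehyde | CC=O | starting material
3 | (E)-[4-(tert-butyldimethylsilyloxy)-2-methylbut-1-en-1-yl]dimethylalane | C[Al](C)/C=C(\C)CCO[Si](C)(C)C(C)(C)C | intermediate
4 | rac-(E)-6-(tert-butyldimethylsilyloxy)-4-methylhex-3-en-2-ol | CC(O)/C=C(\C)CCO[Si](C)(C)C(C)(C)C | intermediate
5 | (2S,3E)-6-(tert-butyldimethylsilyloxy)-4-methylhex-3-en-2-ol | C[C@H](O)/C=C(\C)CCO[Si](C)(C)C(C)(C)C | intermediate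
6 | tert-butyl{[(3E,5S)-5-(1-methoxyethenyloxy)-3-methylhex-3-en-1-yl]oxy}dimethylsilane (mixed ketene acetal) | C=C(OC)O[C@@H](C)/C=C(\C)CCO[Si](C)(C)C(C)(C)C | intermediate
7 | methyl (3S,4E)-3-[2-(tert-butyldimethylsilyloxy)ethyl]-3-methylhex-4-enoate | C/C=C/[C@](C)(CC(=O)OC)CCO[Si](C)(C)C(C)(C)C | intermediate
8 | methyl (3S)-5-(tert-butyldimethylsilyloxy)-3-methyl-3-(5-methyl-1,2,4-trioxolan-3-yl)pentanoate (ozonide, both ring epimers) | CC1OOC(O1)[C@](C)(CC(=O)OC)CCO[Si](C)(C)C(C)(C)C | intermediate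
9 | methyl (3S)-5-(tert-butyldimethylsilyloxy)-3-formyl-3-methylpentanoate | O=C[C@](C)(CC(=O)OC)CCO[Si](C)(C)C(C)(C)C | intermediate
10 | methyl (3S)-3-[2-(tert-butyldimethylsilyloxy)ethyl]-3-methylpent-4-ynoate | C#C[C@](C)(CC(=O)OC)CCO[Si](C)(C)C(C)(C)C | intermediate
11 | methyl (3S,4E)-3-[2-(tert-butyldimethylsilyloxy)ethyl]-3-methyl-5-(tributylstannyl)pent-4-enoate | CCCC[Sn](CCCC)(CCCC)/C=C/[C@](C)(CC(=O)OC)CCO[Si](C)(C)C(C)(C)C | intermediate
12 | (3S,4E)-3-[2-(tert-butyldimethylsilyloxy)ethyl]-3-methyl-5-(tributylstannyl)pent-4-enal | CCCC[Sn](CCCC)(CCCC)/C=C/[C@](C)(CC=O)CCO[Si](C)(C)C(C)(C)C | intermediate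
13 | dimethyl (2-oxopropyl)phosphonate | CC(=O)CP(=O)(OC)OC | starting material
14 | (3E,6R,7E)-6-[2-(tert-butyldimethylsilyloxy)ethyl]-6-methyl-8-(tributylstannyl)octa-3,7-dien-2-one | CCCC[Sn](CCCC)(CCCC)/C=C/[C@](C)(C/C=C/C(C)=O)CCO[Si](C)(C)C(C)(C)C | intermediate
15 | (3E,6R,7E)-6-[2-(tert-butyldimethylsilyloxy)ethyl]-2,6-dimethyl-8-(tributylstannyl)octa-3,7-dien-2-ol | CCCC[Sn](CCCC)(CCCC)/C=C/[C@](C)(C/C=C/C(C)(C)O)CCO[Si](C)(C)C(C)(C)C | intermediate
16 | (3R,5E)-3,7-dimethyl-3-[(E)-2-(tributylstannyl)ethenyl]oct-5-ene-1,7-diol | CCCC[Sn](CCCC)(CCCC)/C=C/[C@](C)(C/C=C/C(C)(C)O)CCO | intermediate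
17 | (3R,5E)-7-hydroxy-3,7-dimethyl-3-[(E)-2-(tributylstannyl)ethenyl]oct-5-enal | CCCC[Sn](CCCC)(CCCC)/C=C/[C@](C)(C/C=C/C(C)(C)O)CC=O | intermediate
18 | pent-3-yn-1-ol | CC#CCCO | starting material
19 | (E)-alkenylzirconocene chloride Cp2Zr(Cl)–C(CH3)=CH–CH2CH2–O–Zr(Cl)Cp2 | C/C(=C\CCO[Zr](Cl)(C1C=CC=C1)C1C=CC=C1)[Zr](Cl)(C1C=CC=C1)C1C=CC=C1 | intermediate
20 | (E)-4-iodopent-3-en-1-ol | OCC/C=C(\C)I | intermediate
21 | (E)-2,5-diiodopent-2-ene | ICC/C=C(\C)I | intermediate
22 | triethyl phosphonoacetate | CCOC(=O)CP(=O)(OCC)OCC | starting material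
23 | ethyl (5E)-2-(diethoxyphosphoryl)-6-iodohept-5-enoate (racemic at C2) | CCOC(=O)C(CC/C=C(\C)I)P(=O)(OCC)OCC | intermediate
24 | ethyl (2E,5R,7E)-9-hydroxy-2-[(E)-4-iodopent-3-en-1-yl]-5,9-dimethyl-5-[(E)-2-(tributylstannyl)ethenyl]deca-2,7-dienoate | CCCC[Sn](CCCC)(CCCC)/C=C/[C@](C)(C/C=C/C(C)(C)O)C/C=C(/C(=O)OCC)CC/C=C(\C)I | intermediate
25 | (2E,5R,7E)-2-[(E)-4-iodopent-3-en-1-yl]-5,9-dimethyl-5-[(E)-2-(tributylstannyl)ethenyl]deca-2,7-diene-1,9-diol | CCCC[Sn](CCCC)(CCCC)/C=C/[C@](C)(C/C=C/C(C)(C)O)C/C=C(/CO)CC/C=C(\C)I | intermediate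
26 | (3E,6R,8E)-10-(tert-butyldimethylsilyloxy)-9-[(E)-4-iodopent-3-en-1-yl]-2,6-dimethyl-6-[(E)-2-(tributylstannyl)ethenyl]deca-3,8-dien-2-ol | CCCC[Sn](CCCC)(CCCC)/C=C/[C@](C)(C/C=C/C(C)(C)O)C/C=C(/CO[Si](C)(C)C(C)(C)C)CC/C=C(\C)I | intermediate
27 | (2E,4R,6E,10E)-7-[(tert-butyldimethylsilyloxy)methyl]-4-[(E)-4-hydroxy-4-methylpent-2-en-1-yl]-4,11-dimethylcycloundeca-2,6,10-trien-1-one | O=C1/C=C/[C@](C)(C/C=C/C(C)(C)O)C/C=C(/CO[Si](C)(C)C(C)(C)C)CC/C=C1\C | intermediate
28 | (1R,2E,4R,6E,10E)-7-[(tert-butyldimethylsilyloxy)methyl]-4-[(E)-4-hydroxy-4-methylpent-2-en-1-yl]-4,11-dimethylcycloundeca-2,6,10-trien-1-ol | O[C@@H]1/C=C/[C@](C)(C/C=C/C(C)(C)O)C/C=C(/CO[Si](C)(C)C(C)(C)C)CC/C=C1\C | intermediate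
29 | (1R,2E,4R,6E,10R,11R)-10,11-epoxy-7-[(tert-butyldimethylsilyloxy)methyl]-4-[(E)-4-hydroxy-4-methylpent-2-en-1-yl]-4,11-dimethylcycloundeca-2,6-dien-1-ol | O[C@@H]1/C=C/[C@](C)(C/C=C/C(C)(C)O)C/C=C(/CO[Si](C)(C)C(C)(C)C)CC[C@H]2O[C@]12C | intermediate
30 | 3-methylbut-2-enoic acid | CC(C)=CC(=O)O | starting material
31 | (1S,2E,4R,6E,10R,11S)-10,11-epoxy-7-[(tert-butyldimethylsilyloxy)methyl]-4-[(E)-4-hydroxy-4-methylpent-2-en-1-yl]-4,11-dimethylcycloundeca-2,6-dien-1-yl 3-methylbut-2-enoate | CC(C)=CC(=O)O[C@H]1/C=C/[C@](C)(C/C=C/C(C)(C)O)C/C=C(/CO[Si](C)(C)C(C)(C)C)CC[C@H]2O[C@]12C | intermediate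
32 | CNP0248133.1, (1S,2E,4R,6E,10R,11S)-10,11-epoxy-7-(hydroxymethyl)-4-[(E)-4-hydroxy-4-methylpent-2-en-1-yl]-4,11-dimethylcycloundeca-2,6-dien-1-yl 3-methylbut-2-enoate | CC(C)=CC(=O)O[C@H]1/C=C/[C@](C)(C/C=C/C(C)(C)O)C/C=C(/CO)CC[C@H]2O[C@]12C | target

**Totals and risk**

Total step count: 22 (19 in the main line, 3 for phosphonate 23). Longest linear sequence: 19 steps (steps 1–11 and 15–22).

The three steps most likely to fail are 18, 19 and 21.

Step 18 (macrocyclisation under CO) may give oligomers or the ring-contracted diene from direct coupling. The fallback separates the two bond formations and closes the ring elsewhere. It sets out from 17 and 23: an intermolecular carbonylative Stille coupling (Pd2(dba)3, AsPh3, CO 3 atm, DMF, 50 °C) joins C2 and C11 through CO to give the open-chain dienone ethyl (5E,8E,10R,12E)-2-(diethoxyphosphoryl)-14-hydroxy-6,10,14-trimethyl-7-oxo-10-(2-oxoethyl)pentadeca-5,8,12-trienoate F1. An intramolecular HWE olefination (K2CO3, 18-crown-6, toluene, 1 mM, 60 °C) then closes the ring at C6=C7 to the macrocyclic dienone ethyl ester F2, whose E-enoate is the ring-cis geometry an eleven-membered ring prefers. Reduction with the (S)-oxazaborolidine and catecholborane gives the (1R)-dienol ethyl ester F3, iBu2AlH reduces the ester to the (1R)-dienol with free hydroxymethyl group F4, and TBSCl with imidazole silylates only the primary alcohol, which comes back to the route at 28.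

Step 19 (CBS reduction) may not distinguish the two alkenyl arms of the ketone. The fallback gives up reagent control at the ketone and uses a resolution with recycling. It sets out from 27: Luche reduction (NaBH4, CeCl3·7H2O, MeOH, −40 °C) gives 28 together with its C1 epimer, the (1S)-dienol F5. The mixture is taken through step 20 unchanged, where only 28 is matched to the D-(−)-tartrate, so the epoxidation acts as a kinetic resolution and the route is rejoined at 29. Unreacted F5 is separated and returned to 27 with MnO2.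

Step 21 (Mitsunobu at a carbinol flanked by a fully substituted oxirane carbon) may be too hindered for SN2 displacement. The fallback replaces inversion by substitution with inversion through the ketone. It sets out from 29: Dess–Martin oxidation gives the epoxy enone F6. A reagent-controlled CBS reduction ((R)-2-methyl-CBS-oxazaborolidine, catecholborane, taking the fully substituted oxiranyl carbon as the large group; the other antipode of the catalyst is used if the sense turns out reversed) gives the threo (1S)-epoxy alcohol F7. Steglich esterification with 30 (DCC, DMAP, CH2Cl2), now with retention, comes back to the route at 31.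

Further compounds
F1 | step 18 | ethyl (5E,8E,10R,12E)-2-(diethoxyphosphoryl)-14-hydroxy-6,10,14-trimethyl-7-oxo-10-(2-oxoethyl)pentadeca-5,8,12-trienoate | CCOC(=O)C(CC/C=C(\C)C(=O)/C=C/[C@](C)(C/C=C/C(C)(C)O)CC=O)P(=O)(OCC)OCC
F2 | step 18 | ethyl (2E,4R,6E,10E)-4-[(E)-4-hydroxy-4-methylpent-2-en-1-yl]-4,11-dimethyl-1-oxocycloundeca-2,6,10-triene-7-carboxylate (numbered as 27) | O=C1/C=C/[C@](C)(C/C=C/C(C)(C)O)C/C=C(/C(=O)OCC)CC/C=C1\C
F3 | step 18 | ethyl (1R,2E,4R,6E,10E)-1-hydroxy-4-[(E)-4-hydroxy-4-methylpent-2-en-1-yl]-4,11-dimethylcycloundeca-2,6,10-triene-7-carboxylate (numbered as 28) | O[C@@H]1/C=C/[C@](C)(C/C=C/C(C)(C)O)C/C=C(/C(=O)OCC)CC/C=C1\C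
F4 | step 18 | (1R,2E,4R,6E,10E)-7-(hydroxymethyl)-4-[(E)-4-hydroxy-4-methylpent-2-en-1-yl]-4,11-dimethylcycloundeca-2,6,10-trien-1-ol | O[C@@H]1/C=C/[C@](C)(C/C=C/C(C)(C)O)C/C=C(/CO)CC/C=C1\C
F5 | step 19 | (1S,2E,4R,6E,10E)-7-[(tert-butyldimethylsilyloxy)methyl]-4-[(E)-4-hydroxy-4-methylpent-2-en-1-yl]-4,11-dimethylcycloundeca-2,6,10-trien-1-ol (C1 epimer of 28) | O[C@H]1/C=C/[C@](C)(C/C=C/C(C)(C)O)C/C=C(/CO[Si](C)(C)C(C)(C)C)CC/C=C1\C
F6 | step 21 | (2E,4R,6E,10R,11S)-10,11-epoxy-7-[(tert-butyldimethylsilyloxy)methyl]-4-[(E)-4-hydroxy-4-methylpent-2-en-1-yl]-4,11-dimethylcycloundeca-2,6-dien-1-one | O=C1/C=C/[C@](C)(C/C=C/C(C)(C)O)C/C=C(/CO[Si](C)(C)C(C)(C)C)CC[C@H]2O[C@]12C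
F7 | step 21 | (1S,2E,4R,6E,10R,11R)-10,11-epoxy-7-[(tert-butyldimethylsilyloxy)methyl]-4-[(E)-4-hydroxy-4-methylpent-2-en-1-yl]-4,11-dimethylcycloundeca-2,6-dien-1-ol (C1 epimer of 29) | O[C@H]1/C=C/[C@](C)(C/C=C/C(C)(C)O)C/C=C(/CO[Si](C)(C)C(C)(C)C)CC[C@H]2O[C@]12C
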